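The earlier runs and the new flask come from a simulation from invented constants.

1. Left-handed product cannot pass half of the charge without exchange, yet Thursday's run, the asked flask followed so far, read 52.1% at 1.00 min, so right-handed substrate was turning into left-handed substrate over the racemization catalyst.

- Thursday's: left-handed substrate 0.40 M; right-handed substrate 0.40 M; partner 1.2 M; racemization catalyst 1.5 mM; the very flask that is asked about, followed so far
- flask: left-handed substrate 0.40 M; partner 1.20 M; racemization catalyst 1.5 mM; right-handed substrate 0.40 M; time 8.0 min

Thursday's run (percent of the left-handed substrate and right-handed substrate together charged)

| time / min | left-handed product / % | right-handed product / % |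
|---|---|---|
| 0.500 | 39.5 | 1.0 |
| 1.00 | 52.1 | 1.1 |
| 1.50 | 58.2 | 2.2 |
| 2.00 | 61.9 | 3.4 |
| 2.50 | 66.7 | 2.7 |
| 3.00 | 69.6 | 3.1 |

(each reading ± 1 percentage point)

- partner is single-handed; left-handed substrate and right-handed substrate are mirror images of each other, charged as a racemate, each of them at the stated concentration
- an excess is below zero if the other one leads
- the handed part of partner does not stay in what it makes, so the products of the two hands are mirror images too

- left-handed product and right-handed product together, in percent of the left-handed substrate and right-handed substrate charged together, at 8.0 min
- excess of left-handed product over right-handed product in the product at 8.0 min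
- whether the exchange between left-handed substrate and right-handed substrate keeps pace with the reaction: how far the product's excess at 8.0 min gets from its value without exchange to its value with instant exchange (above 80% keeps pace, below 20% hardly takes part, else lags behind)

2. I counted in fractions of the charge. With exchange neglected, the first reading gave partner, at its full charge, a pseudo-first-order rate on left-handed substrate of 3.77 min⁻¹.

3. Unreacted substrate then fell from 39.6% at 1.50 min to 27.3% at 3.00 min. That is 0.248 min⁻¹, which I took as the exchange rate.

4. Continued at that rate, 92.1% of the asked flask had reacted at 8.0 min, leaving 38.6% of the partner.

5. So H = 5.86, the hand number: the rate per molecule of left-handed substrate towards partner, over its rate per molecule towards right-handed substrate by the forward exchange step. H is above one, so exchange lags, and if the flow from right-handed substrate balances the loss of left-handed substrate, right-handed substrate should outnumber left-handed substrate by one plus H, 6.86.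

6. One number was not enough: H holds for one moment, 8.0 min, with the exchange rate read from 1.50 min to 3.00 min, and the readings before 1.50 min gave me no exchange rate to put in it.

The forecast gave 92% (87% to 95%), 90.5% (87% to 93%) and "lags behind": “The fraction reached is about 72 %, so exchange lags behind.”

The flask gave 89.6%, 86.9% and "lags behind", 74% of the way.

    partner + left-handed substrate → left-handed product (k = 2.63 L mol⁻¹ min⁻¹)
    partner + right-handed substrate → right-handed product (k = 0.0468 L mol⁻¹ min⁻¹)
    left-handed substrate + racemization catalyst ⇌ right-handed substrate + racemization catalyst, rate k3*[racemization catalyst]*[left-handed substrate] forward; the back reaction follows from the equilibrium constant (k = 1060 L mol⁻¹ min⁻¹)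
    2 racemization catalyst ⇌ resting dimer (K = 17000 L mol⁻¹, k = 2260 L mol⁻¹ min⁻¹)
    racemization catalyst ⇌ dormant form (K = 0.410, k = 0.0168 min⁻¹)

At 8.00 min the asked flask used left-handed substrate 6.2 times as fast by partner as by the forward exchange step alone, and it held right-handed substrate at 6.43 times left-handed substrate, against my 6.86. In the flask charged with 2.0 M of partner, H scaled by that charge and its remaining 62.4% of partner gives a ratio of 16.8; that flask held 15.9, and its excess was 78.4%.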